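**Retrosynthetic overview**
- The C2=C3 double bond is introduced last, by dehydrogenating a saturated cis-2,4-dihydroxy-4-alkylcyclohexanone through its enol silane.
- That cis-diol ketone comes from the achiral 4-alkyl-4-hydroxycyclohexanone; one organocatalytic α-oxygenation desymmetrises the ring and sets both stereocentres.
- The achiral ketone comes from a [5+1] annulation: the ester carbonyl of methyl (11Z)-octadec-11-enoate becomes C4, and both C3–C4 and C4–C5 are made by the two β-carbanions of a ketal-masked pentan-3-one (double homoenolate).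
- The ester comes from a Z-selective Wittig reaction of heptanal with the ylide of methyl 11-bromoundecanoate.
- Only one ring is formed, in the annulation (step 4).

Assumption: methyl 11-bromoundecanoate and 1,5-dichloropentan-3-one are taken as inexpensive catalogue chemicals; "C1–C6" in the text refers to the target numbering (C1 carbonyl, C4 chain-bearing carbinol, C6 secondary carbinol).

**Step 1**
Reactants: 1 methyl 11-bromoundecanoate; 2 triphenylphosphine
Product: 3 (11-methoxy-11-oxoundecyl)triphenylphosphonium bromide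
Conditions: PPh3 (1.05 equiv), MeCN, reflux, 48 h
Reagents that add atoms: none
Why: SN2 quaternisation of the primary bromide by the phosphine gives the Wittig salt; no stereocentre is involved.

**Step 2**
Reactants: 3 (11-methoxy-11-oxoundecyl)triphenylphosphonium bromide; 4 heptanal
Product: 6 methyl (11Z)-octadec-11-enoate, via phosphorus ylide 5 (not isolated)
Conditions: NaN(SiMe3)2 (1.0 equiv), THF, −78 °C; then 4, −78 °C → rt
Reagents that add atoms: none
Why: Salt-free Wittig olefination of a non-stabilised ylide gives the Z-alkene under kinetic control (typically ≥95:5), the phosphonium α-CH being far more acidic than the ester α-CH.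

**Step 3**
Reactants: 7 1,5-dichloropentan-3-one; 8 2,2-dimethylpropane-1,3-diol
Product: 9 2,2-bis(2-chloroethyl)-5,5-dimethyl-1,3-dioxane
Conditions: TsOH·H2O (2 mol %), toluene, Dean–Stark, reflux
Reagents that add atoms: none
Why: Acid-catalysed ketalisation masks the ketone as a dioxane ketal, the form in which β-metallated ketone equivalents are thermally stable.

**Step 4 (key step)**
Reactants: 9 2,2-bis(2-chloroethyl)-5,5-dimethyl-1,3-dioxane; 6 methyl (11Z)-octadec-11-enoate
Product: 12 4-[(10Z)-heptadec-10-en-1-yl]-4-hydroxycyclohexan-1-one, via bis-Grignard reagent 10 (not isolated), via spiroketal carbinol 11 (not isolated)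
Conditions: Mg (2.6 equiv), I2 (cat.), THF, 55 °C; then 6 (0.7 equiv, slow addition), 0 °C → rt; then 3 M aq HCl, THF, 40 °C
Reagents that add atoms: water, O
Why: The two β-carbons of the masked ketone act as a double homoenolate in a di-Grignard [5+1] ester annulation (first addition gives the ketone, the second closes the six-membered ring intramolecularly), so two normally electrophilic carbons are joined at C4; aqueous acid then hydrolyses the ketal, and no stereocentre arises because the two arms are identical.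

**Step 5**
Reactants: 12 4-[(10Z)-heptadec-10-en-1-yl]-4-hydroxycyclohexan-1-one
Product: 14 (2S,4S)-4-[(10Z)-heptadec-10-en-1-yl]-2,4-dihydroxycyclohexan-1-one, via anilinoxy ketone 13 (not isolated)
Conditions: D-proline (30 mol %), PhNO (2.5 equiv, syringe pump), DMF/CHCl3 1:1, 0 °C → rt
Reagents that add atoms: nitrosobenzene, O=Nc1ccccc1
Why: Proline-enamine α-aminoxylation (O-selective nitroso aldol) with D-proline fixes the new carbinol as S, and chair-like axial attack syn to the small axial tertiary OH (chain equatorial) selects one enantiotopic α-carbon and thereby sets the quaternary centre cis to the new OH, while excess PhNO heterolyses the O–N bond in the flask.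

**Step 6**
Reactants: 14 (2S,4S)-4-[(10Z)-heptadec-10-en-1-yl]-2,4-dihydroxycyclohexan-1-one
Product: 16 (4S,6S)-4-[(10Z)-heptadec-10-en-1-yl]-1,4,6-tris[(trimethylsilyl)oxy]cyclohex-1-ene, via bis-silyl ether 15 (not isolated)
Conditions: N-(trimethylsilyl)imidazole (2.5 equiv), CH2Cl2, rt; hexane, filter; then LiN(iPr)2 (1.2 equiv), THF, −78 °C; Me3SiCl (1.5 equiv), −78 → 0 °C
Reagents that add atoms: N-(trimethylsilyl)imidazole, C[Si](C)(C)n1ccnc1; chlorotrimethylsilane, C[Si](C)(C)Cl
Why: Silylation of both hydroxyls followed by kinetic deprotonation, which takes the unhindered α'-CH2 rather than the silyloxy-bearing methine, gives the regiodefined enol silane without touching either stereocentre.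

**Step 7**
Reactants: 16 (4S,6S)-4-[(10Z)-heptadec-10-en-1-yl]-1,4,6-tris[(trimethylsilyl)oxy]cyclohex-1-ene
Product: 18 (4R,6S)-4-[(10Z)-heptadec-10-en-1-yl]-4,6-dihydroxycyclohex-2-en-1-one, via bis-silyl enone 17 (not isolated)
Conditions: Pd(OAc)2 (1.1 equiv), MeCN, rt; then 1 M aq HCl, THF, 0 °C
Reagents that add atoms: none
Why: Saegusa–Ito oxidation (α-palladio ketone, then β-hydride loss from the only adjacent CH2) installs the enone, and cold dilute acid removes both silyl ethers without epimerising the α-carbinol or disturbing the remote Z-alkene.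

**Compound list**
1 | methyl 11-bromoundecanoate | COC(=O)CCCCCCCCCCBr | starting material
2 | triphenylphosphine | c1ccc(cc1)P(c1ccccc1)c1ccccc1 | starting material
3 | (11-methoxy-11-oxoundecyl)triphenylphosphonium bromide | COC(=O)CCCCCCCCCC[P+](c1ccccc1)(c1ccccc1)c1ccccc1.[Br-] | intermediate
4 | heptanal | CCCCCCC=O | starting material
5 | methyl 11-(triphenylphosphoranylidene)undecanoate | COC(=O)CCCCCCCCCC=P(c1ccccc1)(c1ccccc1)c1ccccc1 | intermediate
6 | methyl (11Z)-octadec-11-enoate | CCCCCC/C=C\CCCCCCCCCC(=O)OC | intermediate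
7 | 1,5-dichloropentan-3-one | ClCCC(=O)CCCl | starting material
8 | 2,2-dimethylpropane-1,3-diol | OCC(C)(C)CO | starting material
9 | 2,2-bis(2-chloroethyl)-5,5-dimethyl-1,3-dioxane | ClCCC1(CCCl)OCC(C)(C)CO1 | intermediate
10 | [(5,5-dimethyl-1,3-dioxane-2,2-diyl)di(ethane-2,1-diyl)]bis(chloromagnesium) | Cl[Mg]CCC1(CC[Mg]Cl)OCC(C)(C)CO1 | intermediate
11 | 9-[(10Z)-heptadec-10-en-1-yl]-3,3-dimethyl-1,5-dioxaspiro[5.5]undecan-9-ol | CCCCCC/C=C\CCCCCCCCCC1(O)CCC2(CC1)OCC(C)(C)CO2 | intermediate
12 | 4-[(10Z)-heptadec-10-en-1-yl]-4-hydroxycyclohexan-1-one | CCCCCC/C=C\CCCCCCCCCC1(O)CCC(=O)CC1 | intermediate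
13 | (2S,4S)-4-[(10Z)-heptadec-10-en-1-yl]-4-hydroxy-2-[(phenylamino)oxy]cyclohexan-1-one | CCCCCC/C=C\CCCCCCCCC[C@]1(O)CCC(=O)[C@@H](ONc2ccccc2)C1 | intermediate
14 | (2S,4S)-4-[(10Z)-heptadec-10-en-1-yl]-2,4-dihydroxycyclohexan-1-one (cis-diol) | CCCCCC/C=C\CCCCCCCCC[C@]1(O)CCC(=O)[C@@H](O)C1 | intermediate
15 | (2S,4S)-4-[(10Z)-heptadec-10-en-1-yl]-2,4-bis[(trimethylsilyl)oxy]cyclohexan-1-one | CCCCCC/C=C\CCCCCCCCC[C@]1(O[Si](C)(C)C)CCC(=O)[C@@H](O[Si](C)(C)C)C1 | intermediate
16 | (4S,6S)-4-[(10Z)-heptadec-10-en-1-yl]-1,4,6-tris[(trimethylsilyl)oxy]cyclohex-1-ene | CCCCCC/C=C\CCCCCCCCC[C@]1(O[Si](C)(C)C)CC=C(O[Si](C)(C)C)[C@@H](O[Si](C)(C)C)C1 | intermediate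
17 | (4R,6S)-4-[(10Z)-heptadec-10-en-1-yl]-4,6-bis[(trimethylsilyl)oxy]cyclohex-2-en-1-one | CCCCCC/C=C\CCCCCCCCC[C@]1(O[Si](C)(C)C)C=CC(=O)[C@@H](O[Si](C)(C)C)C1 | intermediate
18 | (4R,6S)-4-[(10Z)-heptadec-10-en-1-yl]-4,6-dihydroxycyclohex-2-en-1-one | CCCCCC/C=C\CCCCCCCCC[C@]1(O)C=CC(=O)[C@@H](O)C1 | target

**Step count**
Total: 7 steps. Longest linear sequence: 6 steps (1, 2, 4, 5, 6, 7); step 3 is a one-step side branch.

**Steps most likely to fail, with fallbacks**

Step 4. The di-Grignard may form sluggishly, or the intermediate ketone may be intercepted intermolecularly. The fallback sets out from 6 and returns at 12, replacing the double homoenolate by an acyl anion followed by a ketyl. iBu2AlH (1.05 equiv, CH2Cl2, −78 °C) reduces 6 to (11Z)-octadec-11-enal F1. Et3N liberates penta-1,4-dien-3-one F2 from 7. Used in threefold excess, F2 takes up the acyl anion of F1 in a thiazolium-carbene Stetter reaction (3-benzyl-5-(2-hydroxyethyl)-4-methylthiazolium chloride 10 mol %, Et3N, dioxane, 70 °C) to give (16Z)-tricosa-1,16-diene-3,6-dione F3. SmI2 (2.2 equiv, THF/MeOH, −78 °C) then generates the ketyl of the chain ketone, which adds 6-endo to the terminal vinyl carbon; protonation of the samarium enolate gives 12.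

Step 5. The cis/trans ratio rests on the axial-OH chair model and may be modest or reversed. The fallback sets out from 12 and returns at 14. If the oxidant enters anti to the tertiary hydroxyl so that the trans diol dominates, L-proline is used under the same conditions to give (2R,4S)-4-[(10Z)-heptadec-10-en-1-yl]-2,4-dihydroxycyclohexan-1-one F4. Its secondary carbinol is inverted by Mitsunobu esterification (4-nitrobenzoic acid, PPh3, diisopropyl azodicarboxylate, THF, 0 °C) to (1S,5S)-5-[(10Z)-heptadec-10-en-1-yl]-5-hydroxy-2-oxocyclohexyl 4-nitrobenzoate F5. K2CO3 (0.2 equiv), MeOH, 0 °C then releases 14.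

Step 7. Pd(OAc)2 may isomerise the Z-alkene or the silyl ethers may be lost too early. The fallback sets out from 16 and returns at 17, using selenoxide elimination in place of palladium. PhSeCl (CH2Cl2, −78 °C) converts the enol silane into 4-[(10Z)-heptadec-10-en-1-yl]-6-(phenylselanyl)-2,4-bis[(trimethylsilyl)oxy]cyclohexan-1-one F6 (both epimers at the selenium-bearing carbon, oxygen-bearing centres as in 15). H2O2, pyridine, CH2Cl2, 0 °C gives 6-(benzeneseleninyl)-4-[(10Z)-heptadec-10-en-1-yl]-2,4-bis[(trimethylsilyl)oxy]cyclohexan-1-one F7, which undergoes syn-elimination to 17; acid desilylation as in step 7 then gives 18.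

**Further compounds**
F1 | step 4 | (11Z)-octadec-11-enal | CCCCCC/C=C\CCCCCCCCCC=O
F2 | step 4 | penta-1,4-dien-3-one | C=CC(=O)C=C
F3 | step 4 | (16Z)-tricosa-1,16-diene-3,6-dione | CCCCCC/C=C\CCCCCCCCCC(=O)CCC(=O)C=C
F4 | step 5 | (2R,4S)-4-[(10Z)-heptadec-10-en-1-yl]-2,4-dihydroxycyclohexan-1-one | CCCCCC/C=C\CCCCCCCCC[C@]1(O)CCC(=O)[C@H](O)C1
F5 | step 5 | (1S,5S)-5-[(10Z)-heptadec-10-en-1-yl]-5-hydroxy-2-oxocyclohexyl 4-nitrobenzoate | CCCCCC/C=C\CCCCCCCCC[C@]1(O)CCC(=O)[C@@H](OC(=O)c2ccc(cc2)[N+](=O)[O-])C1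
F6 | step 7 | 4-[(10Z)-heptadec-10-en-1-yl]-6-(phenylselanyl)-2,4-bis[(trimethylsilyl)oxy]cyclohexan-1-one | CCCCCC/C=C\CCCCCCCCC[C@]1(O[Si](C)(C)C)CC([Se]c2ccccc2)C(=O)[C@@H](O[Si](C)(C)C)C1
F7 | step 7 | 6-(benzeneseleninyl)-4-[(10Z)-heptadec-10-en-1-yl]-2,4-bis[(trimethylsilyl)oxy]cyclohexan-1-one | CCCCCC/C=C\CCCCCCCCC[C@]1(O[Si](C)(C)C)CC([Se](=O)c2ccccc2)C(=O)[C@@H](O[Si](C)(C)C)C1
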